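**Retrosynthetic overview**

1. Target 26 ← methyl ester 24 ← alcohol 22 + umbelliferone 23 (Mitsunobu ether). The propanoate chain of 22 ← the formyl group of aldehyde 19 (Horner–Wadsworth–Emmons, then conjugate reduction).
2. Cyclohexene locants used below: C1 quaternary, C2 CH–CH2O, C3 =C(CH3), C4 =CH, C5 CH–isopropenyl, C6 CH2. Key disconnection: the C3=C4 and C1–C2 bonds, made in one pot from anomeric acetate 13 and alkenyltrifluoroborate 17 by C-alkenylation at C4 and Claisen rearrangement of the resulting 2-alkenyl-dihydropyran 18.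
3. Enabling feature: with the chain carbon on C1 at the aldehyde level, C4=C3–C2–C1–CHO is a γ,δ-unsaturated aldehyde. The formyl carbon and C4 are 1,5-related through C1–C6–C5, so the formyl oxygen can be tied to C4 in a six-membered enol ether ring (O, C4, C5, C6, C1, formyl C) that delivers C1 onto C2.
4. 13 ← enol lactone 11 ← oxo acid 10 ← oxazolidinone-auxiliary alkylation (sets C5). 17 ← but-2-yn-1-ol (syn borylation sets the alkene geometry that becomes C2).
5. Ring order: the dihydropyranone (temporary heterocycle) first, then the cyclohexene in the key step; the coumarin is bought intact.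

Key step: step 10

Assumption: the sodium dienolate of imide 4 should react at its α-carbon on the face opposite to the benzyl group, as the propionyl analogue does, which gives the (R) α-centre; the enol-ester geometry of 6 and 8, the methyl-bearing CH of 10 and the anomeric centre of 13 are left undefined because they converge later.

Step 1
Reactants: 1 (4R)-4-benzyl-1,3-oxazolidin-2-one; 2 3-methylbut-2-enoyl chloride
Product: 4 (4R)-4-benzyl-3-(3-methylbut-2-enoyl)-1,3-oxazolidin-2-one, via lithium oxazolidinide 3 (not isolated)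
Conditions: n-BuLi, THF, −78 °C; then 2, −78 to 0 °C
Reagents that add atoms: none
Why: N-acylation of the lithiated oxazolidinone with an acid chloride is the standard loading of the chiral auxiliary and creates no stereocentre.

Step 2
Reactants: 5 methacrolein
Product: 6 3-bromo-2-methylprop-1-en-1-yl benzoate
Conditions: ZnCl2 (cat.), CH2Cl2, −20 °C to rt
Reagents that add atoms: benzoyl bromide, O=C(Br)c1ccccc1
Why: Lewis-acid-catalysed 1,4-addition of an acyl bromide to an enal (bromide to the β-carbon, acyl group to oxygen) should give the γ-bromo enol ester, a β-cation equivalent of 2-methylpropanal whose enol geometry does not matter because that double bond is re-formed later inside a ring.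

Step 3
Reactants: 4 (4R)-4-benzyl-3-(3-methylbut-2-enoyl)-1,3-oxazolidin-2-one; 6 3-bromo-2-methylprop-1-en-1-yl benzoate
Product: 8 (4R)-4-benzyl-3-[(2R)-5-(benzoyloxy)-4-methyl-2-(prop-1-en-2-yl)pent-4-enoyl]-1,3-oxazolidin-2-one, via sodium dienolate 7 (not isolated)
Conditions: NaN(SiMe3)2, THF, −78 °C; then 6, −78 to −40 °C
Reagents that add atoms: none
Why: Evans alkylation of the chelated Z dienolate (γ-deprotonation of the senecioyl imide) at its α-carbon by SN2 attack on the allylic bromide, on the face opposite to the benzyl group, should set the (R) centre that becomes C5 and leave the isopropenyl group out of conjugation.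

Step 4
Reactants: 8 (4R)-4-benzyl-3-[(2R)-5-(benzoyloxy)-4-methyl-2-(prop-1-en-2-yl)pent-4-enoyl]-1,3-oxazolidin-2-one
Product: 10 (2R)-4-methyl-5-oxo-2-(prop-1-en-2-yl)pentanoic acid, via lithium peroxycarboxylate 9 (not isolated)
Conditions: LiOH, H2O2, THF–H2O, 0 °C; then Na2SO3; then 1 M HCl
Reagents that add atoms: hydrogen peroxide, OO
Why: Hydroperoxide cleavage of the auxiliary attacks the exocyclic imide carbonyl and also perhydrolyses the enol ester, so that sulfite reduction and acidification should free the acid and the latent aldehyde without touching the α-centre.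

Step 5
Reactants: 10 (2R)-4-methyl-5-oxo-2-(prop-1-en-2-yl)pentanoic acid
Product: 11 (3R)-5-methyl-3-(prop-1-en-2-yl)-3,4-dihydro-2H-pyran-2-one
Conditions: PPTS (cat.), toluene, reflux, Dean–Stark
Reagents that add atoms: none
Why: Acid-catalysed dehydrative enol lactonisation of a 5-oxo acid (through its cyclic hydroxy lactone tautomer) can place the enol double bond only towards the methyl-bearing carbon, because the other end of the ring is the acyl carbon.

Step 6
Reactants: 11 (3R)-5-methyl-3-(prop-1-en-2-yl)-3,4-dihydro-2H-pyran-2-one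
Product: 13 (3R)-5-methyl-3-(prop-1-en-2-yl)-3,4-dihydro-2H-pyran-2-yl acetate, via aluminium hemiacetal 12 (not isolated)
Conditions: i-Bu2AlH, CH2Cl2, −78 °C; then Ac2O, pyridine, DMAP, −78 to 0 °C
Reagents that add atoms: acetic anhydride, CC(=O)OC(C)=O
Why: Reductive acetylation of a lactone (hydride addition at −78 °C to a tetrahedral aluminium hemiacetal that is acetylated in situ) should give the α-acetoxy ether, which fixes the future C4 at the aldehyde level with a leaving group; both anomers serve because step 10 passes through the oxocarbenium ion.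

Step 7
Reactants: 14 but-2-yn-1-ol
Product: 15 tert-butyl(but-2-yn-1-yloxy)diphenylsilane
Conditions: imidazole, DMF, rt
Reagents that add atoms: tert-butyl(chloro)diphenylsilane, CC(C)(C)[Si](Cl)(c1ccccc1)c1ccccc1
Why: Standard silylation of a primary alcohol; this silyl ether should survive BF3·OEt2 at low temperature and 200 °C, and an allyl silyl ether, unlike an allyl aryl ether, cannot undergo an aromatic Claisen rearrangement in step 10.

Step 8
Reactants: 15 tert-butyl(but-2-yn-1-yloxy)diphenylsilane
Product: 16 tert-butyl{[(2Z)-3-(4,4,5,5-tetramethyl-1,3,2-dioxaborolan-2-yl)but-2-en-1-yl]oxy}diphenylsilane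
Conditions: CuCl (cat.), Xantphos (cat.), NaOt-Bu (cat.), MeOH, THF, rt
Reagents that add atoms: bis(pinacolato)diboron, CC1(C)OB(OC1(C)C)B1OC(C)(C)C(C)(C)O1
Why: Copper-catalysed formal hydroboration of a propargylic ether (syn borylcupration, then protonation by methanol) should place boron on the alkyne carbon remote from the OCH2 group with hydrogen cis to it, which fixes the alkene geometry later translated into C2.

Step 9
Reactants: 16 tert-butyl{[(2Z)-3-(4,4,5,5-tetramethyl-1,3,2-dioxaborolan-2-yl)but-2-en-1-yl]oxy}diphenylsilane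
Product: 17 potassium {(2Z)-4-[(tert-butyldiphenylsilyl)oxy]but-2-en-2-yl}trifluoroborate
Conditions: KHF2, MeOH–H2O, rt
Reagents that add atoms: potassium hydrogen difluoride, [K+].F[H-]F
Why: Conversion of a pinacol boronic ester into the potassium trifluoroborate with KHF2 is routine and gives the salt that transfers alkenyl groups to oxocarbenium ions.

Step 10
Reactants: 13 (3R)-5-methyl-3-(prop-1-en-2-yl)-3,4-dihydro-2H-pyran-2-yl acetate; 17 potassium {(2Z)-4-[(tert-butyldiphenylsilyl)oxy]but-2-en-2-yl}trifluoroborate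
Product: 19 (1R,2S,5S)-2-{[(tert-butyldiphenylsilyl)oxy]methyl}-1,3-dimethyl-5-(prop-1-en-2-yl)cyclohex-3-ene-1-carbaldehyde, via 2-alkenyl dihydropyran 18 (not isolated)
Conditions: BF3·OEt2, CH2Cl2–MeCN, −40 to 0 °C; then Et3N, volatiles removed, 1,2-dichlorobenzene, 200 °C (sealed tube)
Reagents that add atoms: none
Why: BF3·OEt2 ionises the anomeric acetate to the cyclic oxocarbenium ion, and the alkenyltrifluoroborate transfers its alkenyl group with retention of geometry on the face opposite to the neighbouring isopropenyl group, which forms the C4–C3 bond and the trans dihydropyran 18, an allyl vinyl ether held in a ring. On heating, 18 should undergo the [3,3]-sigmatropic Claisen rearrangement: the methyl-bearing enol-ether carbon bonds to the alkene CH (C1–C2), the O–C4 bond breaks, C3=C4 appears and the ring oxygen leaves as the formyl group on C1. The closest known reaction types are the Lewis-acid-mediated anomeric C-alkenylation of cyclic α-acetoxy ethers with potassium alkenyltrifluoroborates and the thermal Claisen rearrangement of 2-alkenyl-3,4-dihydro-2H-pyrans to cyclohex-3-ene-1-carbaldehydes. The cyclohexene (ring A) closes in this concerted suprafacial shift through the boat transition state that the dihydropyran imposes, with the alkenyl group axial and reaching across the ring, so it is a pericyclic closure and not an ionic exo or endo cyclisation. C1 and C2 are set by that geometry: the new bond forms on the ring face that carries the alkenyl group, so the isopropenyl group trans to it ends cis to the formyl group, and the E alkene places the silyloxymethyl group cis to the formyl group, while the temporary stereocentre at the oxygen-bearing carbon is consumed. The step needs trans alkenylation and an irreversible rearrangement; the adjacent isopropenyl group should secure the first and formation of the C=O bond the second.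

Step 11
Reactants: 19 (1R,2S,5S)-2-{[(tert-butyldiphenylsilyl)oxy]methyl}-1,3-dimethyl-5-(prop-1-en-2-yl)cyclohex-3-ene-1-carbaldehyde
Product: 20 methyl (2E)-3-[(1S,2S,5S)-2-{[(tert-butyldiphenylsilyl)oxy]methyl}-1,3-dimethyl-5-(prop-1-en-2-yl)cyclohex-3-en-1-yl]prop-2-enoate
Conditions: NaH, THF, 0 to 50 °C
Reagents that add atoms: trimethyl phosphonoacetate, COC(=O)CP(=O)(OC)OC
Why: Horner–Wadsworth–Emmons olefination of the non-enolisable neopentyl aldehyde should give the E enoate and adds the two remaining chain carbons without affecting any stereocentre.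

Step 12
Reactants: 20 methyl (2E)-3-[(1S,2S,5S)-2-{[(tert-butyldiphenylsilyl)oxy]methyl}-1,3-dimethyl-5-(prop-1-en-2-yl)cyclohex-3-en-1-yl]prop-2-enoate
Product: 21 methyl 3-[(1R,2R,5S)-2-{[(tert-butyldiphenylsilyl)oxy]methyl}-1,3-dimethyl-5-(prop-1-en-2-yl)cyclohex-3-en-1-yl]propanoate
Conditions: Mg, MeOH, rt
Reagents that add atoms: none
Why: Dissolving-metal conjugate reduction with magnesium in methanol should reduce only the ester-conjugated double bond and leave the ring alkene and the isopropenyl group untouched.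

Step 13
Reactants: 21 methyl 3-[(1R,2R,5S)-2-{[(tert-butyldiphenylsilyl)oxy]methyl}-1,3-dimethyl-5-(prop-1-en-2-yl)cyclohex-3-en-1-yl]propanoate
Product: 22 methyl 3-[(1R,2R,5S)-2-(hydroxymethyl)-1,3-dimethyl-5-(prop-1-en-2-yl)cyclohex-3-en-1-yl]propanoate
Conditions: Bu4NF, AcOH, THF, rt
Reagents that add atoms: none
Why: Fluoride desilylation, buffered with acetic acid so that the alkoxide does not lactonise onto the ester.

Step 14
Reactants: 22 methyl 3-[(1R,2R,5S)-2-(hydroxymethyl)-1,3-dimethyl-5-(prop-1-en-2-yl)cyclohex-3-en-1-yl]propanoate; 23 umbelliferone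
Product: 24 methyl 3-[(1R,2R,5S)-1,3-dimethyl-2-{[(2-oxo-2H-chromen-7-yl)oxy]methyl}-5-(prop-1-en-2-yl)cyclohex-3-en-1-yl]propanoate
Conditions: PPh3, DIAD, THF, 0 °C to rt
Reagents that add atoms: none
Why: Mitsunobu etherification of the primary alcohol with the acidic phenol of umbelliferone reacts at a CH2 group, so no stereocentre is involved, and it brings in the coumarin after all reducing and high-temperature steps.

Step 15
Reactants: 24 methyl 3-[(1R,2R,5S)-1,3-dimethyl-2-{[(2-oxo-2H-chromen-7-yl)oxy]methyl}-5-(prop-1-en-2-yl)cyclohex-3-en-1-yl]propanoate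
Product: 26 3-[(1R,2R,5S)-1,3-dimethyl-2-{[(2-oxo-2H-chromen-7-yl)oxy]methyl}-5-(prop-1-en-2-yl)cyclohex-3-en-1-yl]propanoic acid, via lithium carboxylate 25 (not isolated)
Conditions: LiOH, THF–H2O, rt; then 1 M HCl (pH 2–3)
Reagents that add atoms: lithium hydroxide, [Li+].[OH-]
Why: Saponification of the methyl ester; any hydroxide opening of the coumarin lactone gives the cis-coumarinate, which should close again on acidification.

**Compound list**

1 | (4R)-4-benzyl-1,3-oxazolidin-2-one | O=C1N[C@H](Cc2ccccc2)CO1 | starting material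
2 | 3-methylbut-2-enoyl chloride | CC(C)=CC(=O)Cl | starting material
3 | lithium (4R)-4-benzyl-2-oxo-1,3-oxazolidin-3-ide | O=C1[N-][C@H](Cc2ccccc2)CO1.[Li+] | intermediate
4 | (4R)-4-benzyl-3-(3-methylbut-2-enoyl)-1,3-oxazolidin-2-one | CC(C)=CC(=O)N1[C@H](Cc2ccccc2)COC1=O | intermediate
5 | methacrolein (2-methylprop-2-enal) | C=C(C)C=O | starting material
6 | 3-bromo-2-methylprop-1-en-1-yl benzoate | O=C(OC=C(C)CBr)c1ccccc1 | intermediate
7 | sodium Z dienolate of 4 | C=C(C)/C=C(\[O-])N1[C@H](Cc2ccccc2)COC1=O.[Na+] | intermediate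
8 | (4R)-4-benzyl-3-[(2R)-5-(benzoyloxy)-4-methyl-2-(prop-1-en-2-yl)pent-4-enoyl]-1,3-oxazolidin-2-one | C=C(C)[C@@H](CC(C)=COC(=O)c1ccccc1)C(=O)N1[C@H](Cc2ccccc2)COC1=O | intermediate
9 | lithium (2R)-4-methyl-5-oxo-2-(prop-1-en-2-yl)pentaneperoxoate | C=C(C)[C@@H](CC(C)C=O)C(=O)O[O-].[Li+] | intermediate
10 | (2R)-4-methyl-5-oxo-2-(prop-1-en-2-yl)pentanoic acid | C=C(C)[C@@H](CC(C)C=O)C(=O)O | intermediate
11 | (3R)-5-methyl-3-(prop-1-en-2-yl)-3,4-dihydro-2H-pyran-2-one | C=C(C)[C@@H]1C(=O)OC=C(C)C1 | intermediate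
12 | diisobutylaluminium (3R)-5-methyl-3-(prop-1-en-2-yl)-3,4-dihydro-2H-pyran-2-olate | C=C(C)[C@@H]1C(O[Al](CC(C)C)CC(C)C)OC=C(C)C1 | intermediate
13 | (3R)-5-methyl-3-(prop-1-en-2-yl)-3,4-dihydro-2H-pyran-2-yl acetate | C=C(C)[C@@H]1C(OC(C)=O)OC=C(C)C1 | intermediate
14 | but-2-yn-1-ol | CC#CCO | starting material
15 | tert-butyl(but-2-yn-1-yloxy)diphenylsilane | CC#CCO[Si](c1ccccc1)(c1ccccc1)C(C)(C)C | intermediate
16 | tert-butyl{[(2Z)-3-(4,4,5,5-tetramethyl-1,3,2-dioxaborolan-2-yl)but-2-en-1-yl]oxy}diphenylsilane | C/C(B1OC(C)(C)C(C)(C)O1)=C\CO[Si](c1ccccc1)(c1ccccc1)C(C)(C)C | intermediate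
17 | potassium {(2Z)-4-[(tert-butyldiphenylsilyl)oxy]but-2-en-2-yl}trifluoroborate | C/C([B-](F)(F)F)=C\CO[Si](c1ccccc1)(c1ccccc1)C(C)(C)C.[K+] | intermediate
18 | tert-butyl({(2E)-3-[(2S,3R)-5-methyl-3-(prop-1-en-2-yl)-3,4-dihydro-2H-pyran-2-yl]but-2-en-1-yl}oxy)diphenylsilane | C=C(C)[C@@H]1[C@@H](/C(C)=C/CO[Si](c2ccccc2)(c2ccccc2)C(C)(C)C)OC=C(C)C1 | intermediate
19 | (1R,2S,5S)-2-{[(tert-butyldiphenylsilyl)oxy]methyl}-1,3-dimethyl-5-(prop-1-en-2-yl)cyclohex-3-ene-1-carbaldehyde | C=C(C)[C@@H]1C=C(C)[C@H](CO[Si](c2ccccc2)(c2ccccc2)C(C)(C)C)[C@](C)(C=O)C1 | intermediate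
20 | methyl (2E)-3-[(1S,2S,5S)-2-{[(tert-butyldiphenylsilyl)oxy]methyl}-1,3-dimethyl-5-(prop-1-en-2-yl)cyclohex-3-en-1-yl]prop-2-enoate | C=C(C)[C@@H]1C=C(C)[C@H](CO[Si](c2ccccc2)(c2ccccc2)C(C)(C)C)[C@](C)(/C=C/C(=O)OC)C1 | intermediate
21 | methyl 3-[(1R,2R,5S)-2-{[(tert-butyldiphenylsilyl)oxy]methyl}-1,3-dimethyl-5-(prop-1-en-2-yl)cyclohex-3-en-1-yl]propanoate | C=C(C)[C@@H]1C=C(C)[C@H](CO[Si](c2ccccc2)(c2ccccc2)C(C)(C)C)[C@](C)(CCC(=O)OC)C1 | intermediate
22 | methyl 3-[(1R,2R,5S)-2-(hydroxymethyl)-1,3-dimethyl-5-(prop-1-en-2-yl)cyclohex-3-en-1-yl]propanoate | C=C(C)[C@@H]1C=C(C)[C@H](CO)[C@](C)(CCC(=O)OC)C1 | intermediate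
23 | umbelliferone (7-hydroxy-2H-chromen-2-one) | O=c1ccc2ccc(O)cc2o1 | starting material
24 | methyl 3-[(1R,2R,5S)-1,3-dimethyl-2-{[(2-oxo-2H-chromen-7-yl)oxy]methyl}-5-(prop-1-en-2-yl)cyclohex-3-en-1-yl]propanoate | C=C(C)[C@@H]1C=C(C)[C@H](COc2ccc3ccc(=O)oc3c2)[C@](C)(CCC(=O)OC)C1 | intermediate
25 | lithium 3-[(1R,2R,5S)-1,3-dimethyl-2-{[(2-oxo-2H-chromen-7-yl)oxy]methyl}-5-(prop-1-en-2-yl)cyclohex-3-en-1-yl]propanoate | C=C(C)[C@@H]1C=C(C)[C@H](COc2ccc3ccc(=O)oc3c2)[C@](C)(CCC(=O)[O-])C1.[Li+] | intermediate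
26 | 3-[(1R,2R,5S)-1,3-dimethyl-2-{[(2-oxo-2H-chromen-7-yl)oxy]methyl}-5-(prop-1-en-2-yl)cyclohex-3-en-1-yl]propanoic acid | C=C(C)[C@@H]1C=C(C)[C@H](COc2ccc3ccc(=O)oc3c2)[C@](C)(CCC(=O)O)C1 | target

**Step count and risks**

Total step count: 15. Longest linear sequence: 11 steps (1, 3, 4, 5, 6, 10, 11, 12, 13, 14, 15).

Steps most likely to fail:

Step 10. What may go wrong: alkenyl transfer to the oxocarbenium ion without facial control, elimination or oligomerisation of the enol-ether oxocarbenium ion, and loss of material at 200 °C through retro-hetero-Diels–Alder cleavage of 18 or a carbonyl-ene reaction of the new formyl group with the cis isopropenyl group. Fallback: the two bond formations would be separated. Setting out from 13 and 17, the alkenylation would be run alone at −40 °C and the trans dihydropyran 18 isolated and freed from its cis isomer by chromatography. Then 18 would be treated with i-Bu3Al in CH2Cl2 at −78 to 0 °C, an organoaluminium-promoted Claisen rearrangement that runs at low temperature and reduces the aluminium-bound aldehyde as it forms, to give [(1R,2S,5S)-2-{[(tert-butyldiphenylsilyl)oxy]methyl}-1,3-dimethyl-5-(prop-1-en-2-yl)cyclohex-3-en-1-yl]methanol F1. Dess–Martin oxidation of F1 comes back to the route at 19.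

Step 3. What may go wrong: acyl transfer from the enol benzoate to the dienolate, alkylation at the γ-carbon, or SN2′ attack at the oxygen-bearing carbon of the bromide. Fallback: the aldehyde oxidation level would be reached only after the C–C bond is made. Setting out from 4, dienolate 7 would be alkylated with methyl 2-(bromomethyl)acrylate to give (4R)-4-benzyl-3-[(2R)-4-(methoxycarbonyl)-2-(prop-1-en-2-yl)pent-4-enoyl]-1,3-oxazolidin-2-one F2. Conjugate reduction of the acrylate alone ([(Ph3P)CuH]6 (cat.), PhSiH3, toluene) would give (4R)-4-benzyl-3-[(2R)-5-methoxy-4-methyl-5-oxo-2-(prop-1-en-2-yl)pentanoyl]-1,3-oxazolidin-2-one F3. LiOH and H2O2 would remove the auxiliary to give (2R)-5-methoxy-4-methyl-5-oxo-2-(prop-1-en-2-yl)pentanoic acid F4. Reduction of the methyl ester of F4 with i-Bu2AlH (2.2 equiv, −78 °C; the aluminium carboxylate stays inert) comes back to the route at 10.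

Step 8. What may go wrong: delivery of boron to the wrong alkyne carbon or protodeboronation of the product. Fallback: the alkenyl metal would be made by hydrozirconation instead. Setting out from 15, Cp2Zr(H)Cl (syn addition, zirconium on the less hindered methyl-bearing carbon) followed by I2 would give tert-butyl{[(2E)-3-iodobut-2-en-1-yl]oxy}diphenylsilane F5. Miyaura borylation of F5 (bis(pinacolato)diboron, PdCl2(PPh3)2, PPh3, KOPh, toluene, 50 °C), which keeps the double-bond geometry, comes back to the route at 16.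

Further compounds
F1 | step 10 | [(1R,2S,5S)-2-{[(tert-butyldiphenylsilyl)oxy]methyl}-1,3-dimethyl-5-(prop-1-en-2-yl)cyclohex-3-en-1-yl]methanol | C=C(C)[C@@H]1C=C(C)[C@H](CO[Si](c2ccccc2)(c2ccccc2)C(C)(C)C)[C@](C)(CO)C1
F2 | step 3 | (4R)-4-benzyl-3-[(2R)-4-(methoxycarbonyl)-2-(prop-1-en-2-yl)pent-4-enoyl]-1,3-oxazolidin-2-one | C=C(C)[C@@H](CC(=C)C(=O)OC)C(=O)N1[C@H](Cc2ccccc2)COC1=O
F3 | step 3 | (4R)-4-benzyl-3-[(2R)-5-methoxy-4-methyl-5-oxo-2-(prop-1-en-2-yl)pentanoyl]-1,3-oxazolidin-2-one | C=C(C)[C@@H](CC(C)C(=O)OC)C(=O)N1[C@H](Cc2ccccc2)COC1=O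
F4 | step 3 | (2R)-5-methoxy-4-methyl-5-oxo-2-(prop-1-en-2-yl)pentanoic acid | C=C(C)[C@@H](CC(C)C(=O)OC)C(=O)O
F5 | step 8 | tert-butyl{[(2E)-3-iodobut-2-en-1-yl]oxy}diphenylsilane | C/C(I)=C\CO[Si](c1ccccc1)(c1ccccc1)C(C)(C)C
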